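# Proposed total synthesis of euchrenone b2 (16) by 1,2-aroyl shift of a fully prenylated chalcone epoxide

## Analysis of the target

Euchrenone b2 (16) is an isoflavone: a chromen-4-one (benzo ring A fused to pyranone ring C) that carries ring B on C3. Ring A is fully substituted (C5–OH, C6–prenyl, C7–OH, C8–prenyl). Ring B is a resorcinol with C2'–OH, C4'–OH and a prenyl group on C3', the carbon between the two oxygens. There is no stereocentre and no stable axis, because rotation about C3–C1' is hindered only by the C2'–OH; the problem is one of connectivity and regiochemistry.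

The feature that decides the strategy is the three-carbon bridge C2–C3–C4. Ring B sits on its central carbon C3, directly beside the carbonyl carbon C4 that is bonded to C4a of ring A. This 1,2-diaryl pattern is what biosynthesis makes from the 1,3-diaryl (chalcone/flavanone) pattern by a 1,2-shift, and C3–C4 is the bond such a shift creates.

A second feature helps: before ring C is closed, ring A is a 2,4,6-trioxygenated 3,5-diprenylaroyl group with a mirror plane through C4a and C7. The two ortho oxygens (later O1 and C5–O) and the two prenyl carbons (later C6 and C8) are pairwise equivalent, so ring closure cannot give a regioisomer.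

The sensitive groups are:
- three trisubstituted olefins, each ortho to a phenol, which cyclise to 2,2-dimethylchromans in acid and are attacked by electrophilic oxidants and halogens;
- the C2'–OH, which lies next to the electrophilic C2;
- the pyranone, which is opened by strong aqueous base.

The difficulty is to place three prenyl groups on carbons flanked by two oxygens (C6, C8, C3' and not C5') and to create the hindered C3–aryl connection with all three olefins already present.

## Retrosynthetic reasoning

**16 to 14 (O1–C2 bond and the O-protecting groups).** Ring C is opened at O1–C2 and the five phenols are masked as methoxymethyl (MOM) ethers, giving the α-formyl ketone 14. In 14 the ring A aroyl group is symmetric, so either ortho oxygen closes to the same chromone. The forward step must free an ortho oxygen of ring A before the C2'-oxygen of ring B, so that closure passes through the tetra-ether 15 and not through a benzofuran.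

**14 to 13 (C3–C4 bond, the key disconnection).** The bond between the ketone carbon and the aryl-bearing carbon of 14 is cut, and the aroyl group is returned to the neighbouring carbon (the later C2). This is a retro-1,2-acyl shift and leads to the trans-epoxy ketone 13, which has the linear 1,3-diaryl chain. The cut is made here because the donor ring B can stabilise a cation exactly at the carbon that must receive the aroyl group. The gain is that the whole isoflavone connectivity, with the three prenyl groups in place, comes from a precursor assembled by an aldol condensation. The forward reaction must open the epoxide only at the carbon next to ring B and must let the aroyl group, not hydrogen, migrate.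

**13 to 12 (epoxide oxygen).** Removing the oxirane oxygen gives the E-chalcone 12. The forward epoxidation must be nucleophilic, so that it picks the enone and ignores the three electron-rich prenyl olefins.

**12 to 4 + 10 (Cα=Cβ of the enone).** A retro-aldol condensation divides 12 into the methyl ketone 4 and the aldehyde 10. Both halves already carry all prenyl groups and all protecting groups, and neither can react with itself in a harmful way (10 has no α-hydrogen).

**4 to 3 to 1 + 2 (two ring C–CH2 bonds).** The two prenyl groups of 4 are cut at the ring carbons. 3 arises from the symmetric, commercial acetophenone 1 and two equivalents of 2. The only nucleophilic ring carbons of 1 are the two that must be alkylated, so no regiochemical question arises. Protection of 3 gives 4.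

**10 to 8 to 6 to 5 (C1–CHO and C3–CH2 bonds of ring B).** The formyl group of 10 is removed via the aryllithium 9 to give 8. The prenyl group of 8 is removed via the aryllithium 7 to give 6, the bis-acetal of resorcinol 5. The two acetal groups of 6 direct the first metalation to the carbon between them, which is the later C3' and the position that direct electrophilic prenylation of a resorcinol does not select reliably. The second metalation goes ortho to one acetal, the later C1'.

## Alternatives that were turned down

**Alternative 1:** the textbook cut at C3–C1'. A Suzuki–Miyaura coupling would join 3-iodo-5,7-bis(methoxymethoxy)-6,8-diprenylchromen-4-one A1 to the boronic acid A2. It was turned down for three reasons: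
- A1 is made by iodine-induced cyclisation of an enaminone. With two prenyl olefins beside oxygen atoms the iodonium ion is expected to be captured by the olefins (iodo-etherification).
- Introducing the prenyl groups after the coupling reopens the C6/C8 and C3'/C5' questions.
- A2 is an ortho-alkoxy, electron-rich boronic acid prone to protodeboronation, and the step count is no lower than in the chosen route.

**Alternative 2:** cut at C4–C4a, then insertion of C2. A Friedel–Crafts or Houben–Hoesch acylation of 2,4-diprenylphloroglucinol A3 with the arylacetic acid A4 would give the deoxybenzoin A5, followed by formylation and ring closure. It was turned down because: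
- the strong Lewis or protic acids of the acylation act on free phenols with ortho-prenyl groups and would close chromans in both partners;
- A3 is an air-sensitive triphenol that is not obtained selectively.

A protected, palladium-based version of this logic is kept only as the fallback to the key step.

**Alternative 3:** the oxidative 1,2-aryl shift closest to the biosynthesis. The prenyl-free 2'-hydroxychalcone A6 would be rearranged with Tl(NO3)3 or PhI(OAc)2 in methanol and cyclised to 2'-hydroxygenistein A7; the three prenyl groups would follow by O-allylation and Claisen rearrangement. It was turned down because: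
- trivalent thallium and trivalent iodine attack prenyl olefins faster than the enone, so the prenyl groups must come last;
- on A7 the C5–OH is chelated and hard to alkylate, a C7–O ether rearranges to C6 and to C8, and a C4'–O ether rearranges to C3' and to C5';
- three regiochemical problems are thus reopened at the cost of four to six further steps.

Key step: step 8

Remark on the chemistry: 16 has no stereogenic element. 11 and 14 are racemic, 13 is the racemic trans-epoxide (one enantiomer is drawn in its SMILES), and these centres are erased in steps 6, 8 and 9.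

## Route

Step 1
Reactants: 1 2',4',6'-trihydroxyacetophenone; 2 prenyl bromide (1-bromo-3-methylbut-2-ene)
Product: 3 1-[2,4,6-trihydroxy-3,5-bis(3-methylbut-2-en-1-yl)phenyl]ethan-1-one
Conditions: 2 (2.2 equiv), 10% aq KOH (3 equiv), degassed, 0 °C, argon; then cold dilute AcOH to pH 5
Reagents that add atoms: none
Why: C-alkylation of an acylphloroglucinol polyanion; in water the oxygens are solvated and the soft allylic bromide is taken up by the two equivalent ring carbons, which are the only nucleophilic carbons, so one regioisomer results; a modest yield is expected because O-alkylation and geminal over-alkylation compete.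

Step 2
Reactants: 3 1-[2,4,6-trihydroxy-3,5-bis(3-methylbut-2-en-1-yl)phenyl]ethan-1-one
Product: 4 1-[2,4,6-tris(methoxymethoxy)-3,5-bis(3-methylbut-2-en-1-yl)phenyl]ethan-1-one
Conditions: NaH (3.6 equiv), MOMCl (3.6 equiv), DMF, 0 °C → rt
Reagents that add atoms: chloromethyl methyl ether (MOMCl), COCCl
Why: Williamson-type acetalisation; the hard α-chloro ether reacts at oxygen, and NaH is needed to alkylate the chelated ortho-phenols as well.

Step 3
Reactants: 5 resorcinol
Product: 6 1,3-bis(methoxymethoxy)benzene
Conditions: NaH (2.4 equiv), MOMCl (2.4 equiv), DMF, 0 °C → rt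
Reagents that add atoms: chloromethyl methyl ether (MOMCl), COCCl
Why: standard O-protection that also installs the two directing groups for both metalations.

Step 4
Reactants: 6 1,3-bis(methoxymethoxy)benzene; 2 prenyl bromide
Product: 8 1,3-bis(methoxymethoxy)-2-(3-methylbut-2-en-1-yl)benzene, via 2,6-bis(methoxymethoxy)phenyllithium 7 (not isolated)
Conditions: n-BuLi (1.1 equiv), THF, 0 °C, 1 h; then CuBr·SMe2 (10 mol%), 2 (1.2 equiv), −78 °C → rt
Reagents that add atoms: none
Why: directed ortho-metalation at the carbon between the two cooperating acetal groups, followed by copper-catalysed SN2 allylation; this fixes the prenyl group at the later C3'.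

Step 5
Reactants: 8 1,3-bis(methoxymethoxy)-2-(3-methylbut-2-en-1-yl)benzene
Product: 10 2,4-bis(methoxymethoxy)-3-(3-methylbut-2-en-1-yl)benzaldehyde, via 2,4-bis(methoxymethoxy)-3-prenylphenyllithium 9 (not isolated)
Conditions: n-BuLi (1.3 equiv), TMEDA (1.3 equiv), THF, −20 → 0 °C; then DMF (3 equiv), −78 °C → rt; H2O
Reagents that add atoms: N,N-dimethylformamide (DMF), CN(C)C=O
Why: second directed ortho-metalation, now at the ring carbon ortho to one acetal group (the two such carbons are equivalent), and formylation of the aryllithium with DMF.

Step 6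
Reactants: 4 1-[2,4,6-tris(methoxymethoxy)-3,5-bis(3-methylbut-2-en-1-yl)phenyl]ethan-1-one; 10 2,4-bis(methoxymethoxy)-3-(3-methylbut-2-en-1-yl)benzaldehyde
Product: 12 (E)-3-[2,4-bis(methoxymethoxy)-3-(3-methylbut-2-en-1-yl)phenyl]-1-[2,4,6-tris(methoxymethoxy)-3,5-bis(3-methylbut-2-en-1-yl)phenyl]prop-2-en-1-one, via aldol adduct 11 (not isolated)
Conditions: 50% aq KOH, EtOH/THF, rt, 24–48 h
Reagents that add atoms: none
Why: Claisen–Schmidt condensation; the methyl ketone enolate adds to the non-enolisable aldehyde and E1cB loss of water gives the more stable E-enone; acetal ethers and prenyl groups are inert to base.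

Step 7
Reactants: 12 (E)-chalcone
Product: 13 racemic trans-{3-[2,4-bis(methoxymethoxy)-3-(3-methylbut-2-en-1-yl)phenyl]oxiran-2-yl}[2,4,6-tris(methoxymethoxy)-3,5-bis(3-methylbut-2-en-1-yl)phenyl]methanone
Conditions: 30% aq H2O2 (10 equiv), 2 M aq NaOH (0.5 equiv), MeOH/THF, 0 °C → rt
Reagents that add atoms: hydrogen peroxide, OO
Why: Weitz–Scheffer nucleophilic epoxidation; hydroperoxide adds in conjugate fashion only to the enone, so the three electron-rich prenyl olefins are untouched; the enolate closes after bond rotation to the trans-epoxide (both stereocentres set as the racemic trans pair); no free ortho-phenol is present, so an Algar–Flynn–Oyamada closure cannot occur.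

Step 8
Reactants: 13 racemic trans-epoxy ketone
Product: 14 2-[2,4-bis(methoxymethoxy)-3-(3-methylbut-2-en-1-yl)phenyl]-3-oxo-3-[2,4,6-tris(methoxymethoxy)-3,5-bis(3-methylbut-2-en-1-yl)phenyl]propanal
Conditions: BF3·OEt2 (0.3 equiv), CH2Cl2, −78 → −40 °C, 30 min; Et3N, then aq NaHCO3
Reagents that add atoms: none
Why: BF3 binds the oxirane oxygen and the C–O bond at the carbon bearing ring B ionises, because that cation is stabilised by the ortho- and para-acetal oxygens of ring B while the other oxirane carbon is deactivated by the adjacent carbonyl; this fixes the regiochemistry of opening. The aroyl group then migrates with its bonding pair to the cationic carbon while the BF3-bound oxygen closes to C=O, giving the 2-aryl-3-oxo-propanal and so forming the bond that becomes C3–C4 of 16. The closest known reaction type is the Meinwald rearrangement of α,β-epoxy ketones with 1,2-acyl shift, as used to convert 2'-alkoxychalcone epoxides into α-formyl deoxybenzoins for isoflavones. No ring is closed in this step; ring C closes in step 9 by 6-exo-trig attack of a ring A oxygen on the formyl carbon. The one new stereocentre (C2 of 14) lies between two carbonyl groups, is racemic and enolisable and becomes sp2 in step 9, so no control is needed; the two centres of 13 are destroyed. Acyl migration rather than hydride shift (which would give a 1,2-diketone) is the normal course for epoxy ketones, and here the aroyl group is twisted out of the plane of ring A by its two ortho substituents and migrates like an aliphatic acyl group. Capture of the cation by an ortho-acetal oxygen of ring A (closure to a 3-hydroxyflavanone) would give an oxonium ion that has no nucleophile to remove its methoxymethyl group in this aprotic medium and should revert, while the very electron-rich ring B favours the free cation that undergoes the shift. Catalytic Lewis acid at low temperature without a proton source should leave the five acetal ethers and the three prenyl olefins intact.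

Step 9
Reactants: 14 α-formyl ketone
Product: 16 euchrenone b2, via tetrakis(methoxymethyl) ether 15 (not isolated)
Conditions: 3 M aq HCl (10 equiv), MeOH/THF, rt (ring closure), then 40 °C until all MOM ethers are cleaved
Reagents that add atoms: none
Why: acid-catalysed acetal exchange to methanol; the MOM ether ortho to the ketone is the most labile, so a ring A phenol is freed first and cyclodehydrates onto the formyl group to give chromone 15 before the C2'-oxygen is unmasked; the symmetry of ring A makes both ortho oxygens equivalent, and the four remaining ethers then fall under conditions of the kind used to deprotect prenylated flavonoids.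

## Compound list

1 | 2',4',6'-trihydroxyacetophenone | CC(=O)c1c(O)cc(O)cc1O | starting material
2 | prenyl bromide (1-bromo-3-methylbut-2-ene) | CC(C)=CCBr | starting material
3 | 1-[2,4,6-trihydroxy-3,5-bis(3-methylbut-2-en-1-yl)phenyl]ethan-1-one | CC(=O)c1c(O)c(CC=C(C)C)c(O)c(CC=C(C)C)c1O | intermediate
4 | 1-[2,4,6-tris(methoxymethoxy)-3,5-bis(3-methylbut-2-en-1-yl)phenyl]ethan-1-one | CC(=O)c1c(OCOC)c(CC=C(C)C)c(OCOC)c(CC=C(C)C)c1OCOC | intermediate
5 | resorcinol | Oc1cccc(O)c1 | starting material
6 | 1,3-bis(methoxymethoxy)benzene | COCOc1cccc(OCOC)c1 | intermediate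
7 | 2,6-bis(methoxymethoxy)phenyllithium | [Li]c1c(OCOC)cccc1OCOC | intermediate
8 | 1,3-bis(methoxymethoxy)-2-(3-methylbut-2-en-1-yl)benzene | COCOc1cccc(OCOC)c1CC=C(C)C | intermediate
9 | 2,4-bis(methoxymethoxy)-3-(3-methylbut-2-en-1-yl)phenyllithium | [Li]c1ccc(OCOC)c(CC=C(C)C)c1OCOC | intermediate
10 | 2,4-bis(methoxymethoxy)-3-(3-methylbut-2-en-1-yl)benzaldehyde | O=Cc1ccc(OCOC)c(CC=C(C)C)c1OCOC | intermediate
11 | racemic aldol adduct, 3-hydroxy-3-[2,4-bis(methoxymethoxy)-3-prenylphenyl]-1-[2,4,6-tris(methoxymethoxy)-3,5-diprenylphenyl]propan-1-one | O=C(CC(O)c1ccc(OCOC)c(CC=C(C)C)c1OCOC)c1c(OCOC)c(CC=C(C)C)c(OCOC)c(CC=C(C)C)c1OCOC | intermediate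
12 | (E)-3-[2,4-bis(methoxymethoxy)-3-prenylphenyl]-1-[2,4,6-tris(methoxymethoxy)-3,5-diprenylphenyl]prop-2-en-1-one | O=C(/C=C/c1ccc(OCOC)c(CC=C(C)C)c1OCOC)c1c(OCOC)c(CC=C(C)C)c(OCOC)c(CC=C(C)C)c1OCOC | intermediate
13 | racemic trans-epoxy ketone (2S,3R enantiomer drawn), {3-[2,4-bis(methoxymethoxy)-3-prenylphenyl]oxiran-2-yl}[2,4,6-tris(methoxymethoxy)-3,5-diprenylphenyl]methanone | O=C([C@H]1O[C@@H]1c1ccc(OCOC)c(CC=C(C)C)c1OCOC)c1c(OCOC)c(CC=C(C)C)c(OCOC)c(CC=C(C)C)c1OCOC | intermediate
14 | racemic 2-[2,4-bis(methoxymethoxy)-3-prenylphenyl]-3-oxo-3-[2,4,6-tris(methoxymethoxy)-3,5-diprenylphenyl]propanal (in equilibrium with its enol) | O=CC(c1ccc(OCOC)c(CC=C(C)C)c1OCOC)C(=O)c1c(OCOC)c(CC=C(C)C)c(OCOC)c(CC=C(C)C)c1OCOC | intermediate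
15 | 3-[2,4-bis(methoxymethoxy)-3-prenylphenyl]-5,7-bis(methoxymethoxy)-6,8-diprenylchromen-4-one | O=c1c(-c2ccc(OCOC)c(CC=C(C)C)c2OCOC)coc2c(CC=C(C)C)c(OCOC)c(CC=C(C)C)c(OCOC)c12 | intermediate
16 | euchrenone b2, 3-[2,4-dihydroxy-3-(3-methylbut-2-en-1-yl)phenyl]-5,7-dihydroxy-6,8-bis(3-methylbut-2-en-1-yl)chromen-4-one | CC(C)=CCc1c(O)ccc(-c2coc3c(CC=C(C)C)c(O)c(CC=C(C)C)c(O)c3c2=O)c1O | target

## Step count and risk

Total step count: 9. Longest linear sequence: 7 steps (steps 3, 4, 5, 6, 7, 8, 9, from 5 to 16); the ring A branch (steps 1 and 2) joins at step 6.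

**Step 8 (key step).** The most likely failure is capture of the benzylic cation by an ortho-acetal oxygen of ring A with loss of its methoxymethyl group, which closes a 3-hydroxyflavanone instead of allowing the aroyl shift. The second is Lewis-acid loss of acetal groups followed by addition of a freed phenol to a prenyl olefin. Both are possible because the cation is long-lived and the substrate carries ten Lewis-basic ether oxygens.

The fallback reaches 14 without any cationic step, through a deoxybenzoin; it sets out from 6 and 4 and returns at 14. Bromination of 6 with NBS in MeCN at 0 °C, para to one acetal group, gives 1-bromo-2,4-bis(methoxymethoxy)benzene F1. Deprotonation between the two acetal groups with LDA at −78 °C and alkylation with 2 (CuBr·SMe2 catalysis) gives 1-bromo-2,4-bis(methoxymethoxy)-3-(3-methylbut-2-en-1-yl)benzene F2. Palladium-catalysed α-arylation of ketone 4 with F2 (Pd(OAc)2, P(t-Bu)3·HBF4, NaOtBu, toluene, 70 °C) gives 2-[2,4-bis(methoxymethoxy)-3-prenylphenyl]-1-[2,4,6-tris(methoxymethoxy)-3,5-diprenylphenyl]ethan-1-one F3. Claisen formylation of F3 with ethyl formate and NaH in THF gives 14, which continues with step 9.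

**Step 1.** The most likely failure is loss of material to O-alkylation and to geminal, dearomatising over-alkylation, because the polyanion is ambident and the product is a better nucleophile than 1.

The fallback builds the ring by three directed metalations; it sets out from 2 together with commercial benzene-1,3,5-triol F4 and returns at 4, so that steps 1 and 2 are both replaced. NaH and MOMCl give 1,3,5-tris(methoxymethoxy)benzene F5. Lithiation with n-BuLi and allylation with 2 (CuBr·SMe2) gives 1,3,5-tris(methoxymethoxy)-2-(3-methylbut-2-en-1-yl)benzene F6. Repetition gives 1,3,5-tris(methoxymethoxy)-2,4-bis(3-methylbut-2-en-1-yl)benzene F7. Lithiation of the last ring C–H of F7 and acylation with N-methoxy-N-methylacetamide gives 4.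

**Step 5.** The most likely failure is lateral deprotonation at the benzylic and allylic CH2 of the prenyl group instead of ring metalation, because that position is flanked by both directing groups.

The fallback introduces the formyl group before the prenyl group; it sets out from 5 and returns at 10. Vilsmeier–Haack formylation of 5 (POCl3, DMF, then water) gives 2,4-dihydroxybenzaldehyde F8, and NaH with MOMCl gives 2,4-bis(methoxymethoxy)benzaldehyde F9. Addition of lithium N-methylpiperazide in THF at −20 °C masks the aldehyde as the lithium α-amino alkoxide F10. n-BuLi then removes the ring proton between the two acetal groups (no benzylic C–H is present at this stage). CuBr·SMe2 with 2, followed by aqueous work-up, gives 10.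

**Step 9.** The most likely failure is protonation of a prenyl olefin and capture of the cation by the neighbouring phenol (chroman formation) while the hindered acetal ethers are cleaved. The second is ring closure through the C2'-oxygen if it is unmasked before ring C has closed.

The fallback carries acid-stable allyl groups through the acid step and converts them into prenyl groups at the very end; it sets out from 1 and 6 and returns at 16. The main sequence is repeated with allyl bromide in place of 2:
- 1 gives 1-(3,5-diallyl-2,4,6-trihydroxyphenyl)ethan-1-one F11, and protection gives 1-[3,5-diallyl-2,4,6-tris(methoxymethoxy)phenyl]ethan-1-one F12.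
- 6 gives 2-allyl-1,3-bis(methoxymethoxy)benzene F13, and metalation with formylation gives 3-allyl-2,4-bis(methoxymethoxy)benzaldehyde F14.
- Claisen–Schmidt condensation of F12 and F14 gives the triallyl (E)-chalcone F15, alkaline H2O2 gives the trans-epoxide F16, and BF3·OEt2 gives the α-formyl ketone F17.
- Methanolic HCl on F17 gives 6,8-diallyl-3-(3-allyl-2,4-dihydroxyphenyl)-5,7-dihydroxychromen-4-one F18.
- Threefold olefin cross-metathesis of F18 with 2-methylbut-2-ene (second-generation Grubbs catalyst, CH2Cl2, 40 °C), a reaction type that tolerates free phenols, gives 16.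

## Further compounds

F1 | step 8 | 1-bromo-2,4-bis(methoxymethoxy)benzene | COCOc1ccc(Br)c(OCOC)c1
F2 | step 8 | 1-bromo-2,4-bis(methoxymethoxy)-3-(3-methylbut-2-en-1-yl)benzene | COCOc1ccc(Br)c(OCOC)c1CC=C(C)C
F3 | step 8 | 2-[2,4-bis(methoxymethoxy)-3-(3-methylbut-2-en-1-yl)phenyl]-1-[2,4,6-tris(methoxymethoxy)-3,5-bis(3-methylbut-2-en-1-yl)phenyl]ethan-1-one | O=C(Cc1ccc(OCOC)c(CC=C(C)C)c1OCOC)c1c(OCOC)c(CC=C(C)C)c(OCOC)c(CC=C(C)C)c1OCOC
F4 | step 1 | benzene-1,3,5-triol (phloroglucinol) | Oc1cc(O)cc(O)c1
F5 | step 1 | 1,3,5-tris(methoxymethoxy)benzene | COCOc1cc(OCOC)cc(OCOC)c1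
F6 | step 1 | 1,3,5-tris(methoxymethoxy)-2-(3-methylbut-2-en-1-yl)benzene | COCOc1cc(OCOC)c(CC=C(C)C)c(OCOC)c1
F7 | step 1 | 1,3,5-tris(methoxymethoxy)-2,4-bis(3-methylbut-2-en-1-yl)benzene | COCOc1cc(OCOC)c(CC=C(C)C)c(OCOC)c1CC=C(C)C
F8 | step 5 | 2,4-dihydroxybenzaldehyde | O=Cc1ccc(O)cc1O
F9 | step 5 | 2,4-bis(methoxymethoxy)benzaldehyde | O=Cc1ccc(OCOC)cc1OCOC
F10 | step 5 | lithium [2,4-bis(methoxymethoxy)phenyl](4-methylpiperazin-1-yl)methanolate | [Li]OC(c1ccc(OCOC)cc1OCOC)N1CCN(C)CC1
F11 | step 9 | 1-(3,5-diallyl-2,4,6-trihydroxyphenyl)ethan-1-one | CC(=O)c1c(O)c(CC=C)c(O)c(CC=C)c1O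
F12 | step 9 | 1-[3,5-diallyl-2,4,6-tris(methoxymethoxy)phenyl]ethan-1-one | CC(=O)c1c(OCOC)c(CC=C)c(OCOC)c(CC=C)c1OCOC
F13 | step 9 | 2-allyl-1,3-bis(methoxymethoxy)benzene | COCOc1cccc(OCOC)c1CC=C
F14 | step 9 | 3-allyl-2,4-bis(methoxymethoxy)benzaldehyde | O=Cc1ccc(OCOC)c(CC=C)c1OCOC
F15 | step 9 | (E)-3-[3-allyl-2,4-bis(methoxymethoxy)phenyl]-1-[3,5-diallyl-2,4,6-tris(methoxymethoxy)phenyl]prop-2-en-1-one | O=C(/C=C/c1ccc(OCOC)c(CC=C)c1OCOC)c1c(OCOC)c(CC=C)c(OCOC)c(CC=C)c1OCOC
F16 | step 9 | racemic trans-{3-[3-allyl-2,4-bis(methoxymethoxy)phenyl]oxiran-2-yl}[3,5-diallyl-2,4,6-tris(methoxymethoxy)phenyl]methanone (one enantiomer drawn) | O=C([C@H]1O[C@@H]1c1ccc(OCOC)c(CC=C)c1OCOC)c1c(OCOC)c(CC=C)c(OCOC)c(CC=C)c1OCOC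
F17 | step 9 | racemic 2-[3-allyl-2,4-bis(methoxymethoxy)phenyl]-3-[3,5-diallyl-2,4,6-tris(methoxymethoxy)phenyl]-3-oxopropanal | O=CC(c1ccc(OCOC)c(CC=C)c1OCOC)C(=O)c1c(OCOC)c(CC=C)c(OCOC)c(CC=C)c1OCOC
F18 | step 9 | 6,8-diallyl-3-(3-allyl-2,4-dihydroxyphenyl)-5,7-dihydroxychromen-4-one | C=CCc1c(O)ccc(-c2coc3c(CC=C)c(O)c(CC=C)c(O)c3c2=O)c1O
A1 | alternative 1 | 3-iodo-5,7-bis(methoxymethoxy)-6,8-bis(3-methylbut-2-en-1-yl)chromen-4-one | O=c1c(I)coc2c(CC=C(C)C)c(OCOC)c(CC=C(C)C)c(OCOC)c12
A2 | alternative 1 | [2,4-bis(methoxymethoxy)-3-(3-methylbut-2-en-1-yl)phenyl]boronic acid | COCOc1ccc(B(O)O)c(OCOC)c1CC=C(C)C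
A3 | alternative 2 | 2,4-bis(3-methylbut-2-en-1-yl)benzene-1,3,5-triol | CC(C)=CCc1c(O)cc(O)c(CC=C(C)C)c1O
A4 | alternative 2 | 2-[2,4-dihydroxy-3-(3-methylbut-2-en-1-yl)phenyl]acetic acid | OC(=O)Cc1ccc(O)c(CC=C(C)C)c1O
A5 | alternative 2 | 2-[2,4-dihydroxy-3-(3-methylbut-2-en-1-yl)phenyl]-1-[2,4,6-trihydroxy-3,5-bis(3-methylbut-2-en-1-yl)phenyl]ethan-1-one | O=C(Cc1ccc(O)c(CC=C(C)C)c1O)c1c(O)c(CC=C(C)C)c(O)c(CC=C(C)C)c1O
A6 | alternative 3 | (E)-3-[2,4-bis(methoxymethoxy)phenyl]-1-[2-hydroxy-4,6-bis(methoxymethoxy)phenyl]prop-2-en-1-one | COCOc1ccc(/C=C/C(=O)c2c(O)cc(OCOC)cc2OCOC)c(OCOC)c1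
A7 | alternative 3 | 2'-hydroxygenistein, 3-(2,4-dihydroxyphenyl)-5,7-dihydroxychromen-4-one | O=c1c(-c2ccc(O)cc2O)coc2cc(O)cc(O)c12
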